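**Retrosynthetic overview**
- The target is natural (2R,3'E,7'E)-α-tocotrienol; its only stereocentre (C2) and the pyran ring (O1–C2 bond) are made in the last step.
- Key disconnection: O1–C2, back to the achiral open-chain hydroquinone 8 (2-geranylgeranyl-3,5,6-trimethylhydroquinone) by a proposed catalytic enantioselective hydroalkoxylation.
- 8 comes from a hexasubstituted aryl bromide and all-E geranylgeranyl bromide by arylcopper allylation, then CAN demethylation and dithionite reduction.
- The 3'E and 7'E alkenes are the 6E and 10E alkenes of geranylgeraniol and are never touched.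
- Ring order: the aromatic ring is purchased; the dihydropyran ring is formed last.

Assumption: commercial all-E geranylgeraniol is chromatographed to >98% 2E before use (2Z material would erode ee in Step 7). The catalyst antipode that gives 2R is chosen by trial.

**Step 1**
Reactants: 1, 2,3,5-trimethylhydroquinone
Product: 2, 1,4-dimethoxy-2,3,5-trimethylbenzene
Conditions: Me2SO4, K2CO3, acetone, reflux, N2
Reagents that add atoms: dimethyl sulfate, COS(=O)(=O)OC
Why: Williamson O-methylation of both phenols masks the oxidation-prone hydroquinone for the organometallic step.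

**Step 2**
Reactants: 2, 1,4-dimethoxy-2,3,5-trimethylbenzene
Product: 3, 1-bromo-2,5-dimethoxy-3,4,6-trimethylbenzene
Conditions: NBS, MeCN, 0 °C to rt, dark
Reagents that add atoms: N-bromosuccinimide, O=C1CCC(=O)N1Br
Why: Electrophilic aromatic bromination at the only free position of an activated arene.

**Step 3**
Reactants: 4, (2E,6E,10E)-geranylgeraniol
Product: 5, (2E,6E,10E)-geranylgeranyl bromide
Conditions: MsCl, Et3N, CH2Cl2, −40 °C; then LiBr, THF, −40 to 0 °C; used crude
Reagents that add atoms: lithium bromide, [Li+].[Br-]
Why: Mesylation then SN2 bromide displacement at the primary allylic carbon gives the bromide without allylic transposition or loss of 2E geometry at low temperature.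

**Step 4**
Reactants: 3, 1-bromo-2,5-dimethoxy-3,4,6-trimethylbenzene; 5, (2E,6E,10E)-geranylgeranyl bromide
Product: 6, 1-[(2E,6E,10E)-3,7,11,15-tetramethylhexadeca-2,6,10,14-tetraen-1-yl]-2,5-dimethoxy-3,4,6-trimethylbenzene
Conditions: 3, n-BuLi, THF, −78 °C; CuBr·SMe2, −78 to −40 °C; then 5, −78 to 0 °C
Reagents that add atoms: none
Why: Br/Li exchange and α-selective (SN2) allylation of the arylcopper by the primary allylic bromide; SN2' would create a quaternary carbon and is disfavoured, and the alkene geometry is not touched.

**Step 5**
Reactants: 6, the geranylgeranyl dimethoxyarene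
Product: 7, 2,3,5-trimethyl-6-[(2E,6E,10E)-3,7,11,15-tetramethylhexadeca-2,6,10,14-tetraen-1-yl]cyclohexa-2,5-diene-1,4-dione
Conditions: CAN (3 equiv), MeCN/H2O 4:1, 0 °C, 15 min
Reagents that add atoms: water, O (quinone oxygens come from water; both OCH3 groups leave as methanol)
Why: Oxidative demethylation of a p-dimethoxyarene to the p-quinone; the electron-rich arene is oxidised much faster than isolated trisubstituted alkenes at 0 °C.

**Step 6**
Reactants: 7, the geranylgeranyl trimethylbenzoquinone
Product: 8, 2,3,5-trimethyl-6-[(2E,6E,10E)-3,7,11,15-tetramethylhexadeca-2,6,10,14-tetraen-1-yl]benzene-1,4-diol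
Conditions: Na2S2O4, NaHCO3, degassed Et2O/H2O, rt; used at once under Ar
Reagents that add atoms: none
Why: Dithionite reduction of quinone to hydroquinone under buffered, non-acidic conditions that do not trigger racemic cyclisation.

**Step 7 (proposed new transformation)**
Reactants: 8, 2-geranylgeranyl-3,5,6-trimethylhydroquinone
Product: 9, (2R)-2,5,7,8-tetramethyl-2-[(3E,7E)-4,8,12-trimethyltrideca-3,7,11-trien-1-yl]chroman-6-ol ((R)-α-tocotrienol, target)
Conditions: IDPi (confined BINOL-derived imidodiphosphorimidate Brønsted acid, 3,3'-aryl groups screened, N-triflyl core; 5 mol %; its enantiomer chosen for (2R)-9), degassed cyclohexane, 25–40 °C, Ar, dark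
Reagents that add atoms: none (isomerisation)
Why: Proposed new method: the confined chiral acid acts as a small-molecule tocopherol cyclase. The ortho-OH hydrogen-bonds to a basic oxygen of the IDPi anion while the acidic N–H protonates C2' (Si face) of the one alkene within reach of that OH, and the phenol oxygen closes on the Re face of C3' in a concerted, asynchronous Markovnikov anti-addition through a six-membered chair-like transition state, which sets 2R. The three distal alkenes have no internal nucleophile and would need an unassisted tertiary cation in a non-polar solvent, and the C3' cation cannot be captured by the 6',7'-alkene (only 4- or 5-ring closures are possible), so site selectivity is expected. The closest known reaction types are IDPi-catalysed intramolecular hydroalkoxylation of unactivated alkenes by aliphatic alcohols, racemic acid-catalysed cyclisation of ortho-prenylphenols to 2,2-dialkylchromans, and the enzymatic tocopherol-cyclase reaction.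

**Compound list**
1 | 2,3,5-trimethylhydroquinone | Oc1cc(C)c(O)c(C)c1C | starting material
2 | 1,4-dimethoxy-2,3,5-trimethylbenzene | COc1cc(C)c(OC)c(C)c1C | intermediate
3 | 1-bromo-2,5-dimethoxy-3,4,6-trimethylbenzene | COc1c(Br)c(C)c(OC)c(C)c1C | intermediate
4 | (2E,6E,10E)-geranylgeraniol | CC(C)=CCC/C(C)=C/CC/C(C)=C/CC/C(C)=C/CO | starting material
5 | (2E,6E,10E)-geranylgeranyl bromide | CC(C)=CCC/C(C)=C/CC/C(C)=C/CC/C(C)=C/CBr | intermediate
6 | 1-[(2E,6E,10E)-geranylgeranyl]-2,5-dimethoxy-3,4,6-trimethylbenzene | COc1c(C/C=C(\C)CC/C=C(\C)CC/C=C(\C)CCC=C(C)C)c(C)c(OC)c(C)c1C | intermediate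
7 | 2-[(2E,6E,10E)-geranylgeranyl]-3,5,6-trimethyl-1,4-benzoquinone | CC1=C(C)C(=O)C(C/C=C(\C)CC/C=C(\C)CC/C=C(\C)CCC=C(C)C)=C(C)C1=O | intermediate
8 | 2-[(2E,6E,10E)-geranylgeranyl]-3,5,6-trimethylbenzene-1,4-diol | Oc1c(C/C=C(\C)CC/C=C(\C)CC/C=C(\C)CCC=C(C)C)c(C)c(O)c(C)c1C | intermediate
9 | (2R,3'E,7'E)-α-tocotrienol | CC(C)=CCC/C(C)=C/CC/C(C)=C/CC[C@]1(C)CCc2c(C)c(O)c(C)c(C)c2O1 | target

**Totals**
Total steps: 7. Longest linear sequence: 6 (Steps 1, 2, 4, 5, 6, 7 from compound 1).

**Three steps most likely to fail**
1. Step 7 (proposed new step). Risks are modest methyl-versus-chain facial discrimination, acid-initiated polyene cyclisation or alkene migration, and air oxidation of 8. Fallback with known chemistry: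
   - Pd-catalysed asymmetric allylic etherification (Trost-type, intramolecular) of a 6-O-TBS phenol carrying an (E)-allylic carbonate gives (S)-6-(TBSO)-2,5,7,8-tetramethyl-2-vinylchromane.
   - 9-BBN hydroboration and B-alkyl Suzuki–Miyaura coupling with (1E,5E)-1-iodo-2,6,10-trimethylundeca-1,5,9-triene follow; the iodide comes from Zr-catalysed methylalumination/iodination of (E)-6,10-dimethylundeca-5,9-dien-1-yne.
   - TBAF deprotection gives 9.
2. Step 4. Risks are SN2' (branched) product, partial loss of 2E geometry, and sluggish reaction of the di-ortho-substituted arylcopper. Fallback: BF3·OEt2-mediated addition of (E,E,E)-geranylgeranyl tributylstannane to 2,3,5-trimethyl-1,4-benzoquinone at −78 °C, which gives hydroquinone 8 directly and removes Steps 1, 2, 5 and 6.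
3. Step 5. Risk is over-oxidation of the tetraene or ring chemistry during CAN demethylation. Fallback: change the protecting-group strategy to bis-SEM ethers of 1, with directed ortho-lithiation (n-BuLi/TMEDA), the same copper-mediated allylation, and fluoride deprotection (TBAF, DMPU, 50 °C), so 8 is reached with no oxidant.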